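## Retrosynthetic overview

1. Target 32 is (5S,9S,10S,13E)-labda-7,13-dien-15-yl hydrogen malonate. The half ester comes from alcohol 30 and Meldrum's acid, C17 and the C7=C8 alkene from a C8 enol triflate, and C12–C15 from a B-alkyl Suzuki coupling onto a C11=C12 vinyl group.
2. Feature on which the strategy rests: ring B (C5–C10) is a cyclohexene spanning the C5–C10 ring fusion, and C9 carries C11. With C11 as an acyl group and C8 oxygenated, ring B is a Diels–Alder retron (diene C5=C6–C7=C8–O, dienophile C9=C10) and the ring A carbons C1–C4 are the tether.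
3. Key disconnection: C5–C10 and C8–C9 of adduct 17. Rings A and B close together in one enantioselective intramolecular [4+2] of the achiral triene 16; no ring exists before that step.
4. Triene 16 comes from enal 15 by silyl dienol ether formation; cross-metathesis with crotonaldehyde supplies C7–C8, alkyne methylalumination sets the E C9=C10 bond with C20, and copper-catalysed conjugate addition to 3-methylbut-2-enal builds the quaternary C4.

Key step: step 8

Remark 1: labdane numbering is used for all ring compounds; the target is read as 5α-H, 10β-CH3, 9β side chain, 13E.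
Remark 2: the (R,R) ligand is chosen from the square-planar chelate model of these copper catalysts, in which the (S,S) ligand exposes the Re face of the imide α-carbon, whereas here C8 must bond to the Si face of C9.

## Route

Step 1
Reactants: 1 (5-chloropent-1-yn-1-yl)trimethylsilane; 2 3-methylbut-2-enal
Product: 5 3,3-dimethyl-8-(trimethylsilyl)oct-7-ynal, via alkylmagnesium chloride 3 (not isolated), via trimethylsilyl enol ether 4 (not isolated)
Conditions: Mg, THF, reflux; then CuBr·SMe2 (5 mol%), Me3SiCl, HMPA, 2, THF, −78 °C; then 1 M HCl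
Reagents that add atoms: none
Why: Chlorosilane-accelerated, copper-catalysed conjugate addition of a Grignard reagent to a β,β-disubstituted enal forms the C3–C4 bond and the quaternary C4, the adduct being trapped as its silyl enol ether and released as the aldehyde by mild acid, which the alkynylsilane survives.

Step 2
Reactants: 5
Product: 7 4,4-dimethylnon-1-en-8-yne, via silylated enyne 6 (not isolated)
Conditions: MePPh3Br, KN(SiMe3)2, THF, 0 °C to rt; then MeOH, K2CO3 (cat.), rt
Reagents that add atoms: methyltriphenylphosphonium bromide, C[P+](c1ccccc1)(c1ccccc1)c1ccccc1.[Br-]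
Why: Wittig methylenation of the unhindered aldehyde gives the allyl group that serves as the masked enal, and methoxide-catalysed methanolysis of the C(sp)–Si bond in the same flask frees the terminal alkyne.

Step 3
Reactants: 7
Product: 9 ethyl (2E)-3,7,7-trimethyldeca-2,9-dienoate, via alkenylalane 8 (not isolated)
Conditions: Me3Al, Cp2ZrCl2 (25 mol%), CH2Cl2, 0 °C to rt; then ClCO2Et, 0 °C to rt
Reagents that add atoms: trimethylaluminium, C[Al](C)C; ethyl chloroformate, CCOC(=O)Cl
Why: Negishi zirconium-catalysed syn-methylalumination of the terminal alkyne puts CH3 (C20) on C10 and aluminium on C9 on the same side, and acylation of the alkenylalane with retention gives the E enoate with C20 cis to the ester; the monosubstituted alkene is carbometalated far more slowly.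

Step 4
Reactants: 9
Product: 10 (2E)-3,7,7-trimethyldeca-2,9-dienoic acid
Conditions: LiOH, THF/MeOH/H2O, 50 °C; then 1 M HCl
Reagents that add atoms: lithium hydroxide, [Li+].[OH-]
Why: Saponification of the β,β-disubstituted enoate by acyl–oxygen cleavage; the conjugated E alkene is the thermodynamic isomer and should not move.

Step 5
Reactants: 10; 11 oxazolidin-2-one
Product: 13 3-[(2E)-3,7,7-trimethyldeca-2,9-dienoyl]oxazolidin-2-one, via mixed pivalic anhydride 12 (not isolated)
Conditions: t-BuCOCl, Et3N, THF, −20 °C; then 11, LiCl, rt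
Reagents that add atoms: none
Why: N-Acylation of the oxazolidinone through the mixed pivalic anhydride under LiCl/Et3N activation needs no strong base and leaves the E-trisubstituted enoyl unit untouched.

Step 6
Reactants: 13; 14 (E)-but-2-enal
Product: 15 3-[(2E,9E)-3,7,7-trimethyl-11-oxoundeca-2,9-dienoyl]oxazolidin-2-one
Conditions: second-generation Hoveyda–Grubbs catalyst RuCl2(H2IMes)(=CH-C6H4-2-O-i-Pr) (5 mol%), excess 14, CH2Cl2, 40 °C
Reagents that add atoms: none
Why: Olefin cross-metathesis couples the monosubstituted alkene with crotonaldehyde to the E enal (C6=C7–C8HO), while the trisubstituted, electron-poor enoyl alkene is inert to the catalyst.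

Step 7
Reactants: 15
Product: 16 3-[(2E,8E,10E)-11-(tert-butyldimethylsilyloxy)-3,7,7-trimethylundeca-2,8,10-trienoyl]oxazolidin-2-one
Conditions: TBSOTf (1.1 equiv), Et3N, CH2Cl2, −78 to 0 °C
Reagents that add atoms: tert-butyldimethylsilyl triflate, CC(C)(C)[Si](C)(C)OS(=O)(=O)C(F)(F)F
Why: Vinylogous soft enolisation (O-silylation of the enal, then γ-deprotonation at C5) gives the 1-silyloxydiene; the s-trans enal leads to the E enol ether, the quaternary C4 enforces the E C5=C6 bond, and the less basic imide carbonyl is not silylated at low temperature.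

Step 8
Reactants: 16
Product: 17 trans-decalin imide (C6=C7; 5α-H; 10β-CH3; 8β-OTBS; 9β-acyl oxazolidinone)
Conditions: [Cu((R,R)-t-Bu-box)](SbF6)2 (10 mol%, from CuCl2, 2,2'-isopropylidenebis[(4R)-4-tert-butyl-2-oxazoline] and AgSbF6), 4 Å molecular sieves, CH2Cl2, −20 °C to rt
Reagents that add atoms: none
Why: The cationic divalent copper centre chelates both imide carbonyls and lowers the LUMO of the C9=C10 alkene, so the electron-rich C5 terminus of the silyloxydiene bonds to the β-carbon C10 slightly ahead of C8–C9 closure in a concerted, asynchronous [4+2] (a stepwise Mukaiyama–Michael/aldol closure would give the same adduct). The closest known reaction is the copper bis(oxazoline)-catalysed intramolecular Diels–Alder reaction of trienoyl oxazolidinones, stretched here to a dienophile with a methyl group on its β-carbon. Ring B is the six-membered ring of the cycloaddition itself, and ring A closes in the fused mode through the C1–C4 tether, the C5–C10 bond forming as a 6-exo attack with both reacting π bonds outside the new ring. C9 and C10 are related by the E geometry of the dienophile (C11 and the C10 methyl cis), C5 by the acyl-endo, tether-exo transition state (trans fusion), and C8 by the E enol ether together with the endo rule (silyloxy cis to C11). The absolute configuration should follow from the (R,R) ligand, whose tert-butyl group shields the Re face of C9 in the s-cis chelate so that C8 adds to the Si face. The step needs endo, facial and "ortho" selectivity, which are secured by two-point chelation, by the matched donor (C8–O) and acceptor (C11=O) polarity, and by the C4 gem-dimethyl group that favours the folded tether.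

Step 9
Reactants: 17
Product: 18 C11 alcohol (8β-OTBS; C6=C7; 9β-CH2OH)
Conditions: LiBH4, MeOH (1 equiv), THF, 0 °C
Reagents that add atoms: none
Why: Reductive removal of the N-acyl oxazolidinone: hydride attacks the exocyclic carbonyl and the released aldehyde is reduced in situ to the primary alcohol, without touching the silyl ether, the ring alkene or C9.

Step 10
Reactants: 18
Product: 19 C11 aldehyde (8β-OTBS; C6=C7; 9β-CHO)
Conditions: Dess–Martin periodinane, NaHCO3, CH2Cl2, 0 °C to rt
Reagents that add atoms: none
Why: Dess–Martin oxidation under buffered, non-basic conditions stops at the aldehyde and avoids β-elimination of the C8 silyloxy group.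

Step 11
Reactants: 19
Product: 20 C11=C12 vinyl compound (8β-OTBS; C6=C7; 9β-CH=CH2)
Conditions: Tebbe reagent Cp2Ti(μ-CH2)(μ-Cl)AlMe2, pyridine, THF/toluene, −40 to 0 °C
Reagents that add atoms: Tebbe reagent, C[Al-]1(C)C[Ti](C2C=CC=C2)(C2C=CC=C2)[Cl+]1
Why: Tebbe methylenation is non-basic, so the hindered, enolisable β-silyloxy aldehyde should give the vinyl group without epimerisation at C9 or elimination across C8–C9.

Step 12
Reactants: 21 ethyl acetoacetate
Product: 22 ethyl (2E)-3-(trifluoromethylsulfonyloxy)but-2-enoate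
Conditions: Tf2O, aq. Me4NOH, hexane, 5 °C
Reagents that add atoms: triflic anhydride, O=S(=O)(OS(=O)(=O)C(F)(F)F)C(F)(F)F
Why: O-Triflation of the non-chelated tetramethylammonium enolate of the β-keto ester gives the E enol triflate (a chelated lithium enolate would give Z), which fixes the future C13=C14 geometry.

Step 13
Reactants: 20; 22
Product: 24 ethyl (13E)-8β-(tert-butyldimethylsilyloxy)-17-norlabda-6,13-dien-15-oate, via B-alkyl-9-BBN 23 (not isolated)
Conditions: 9-BBN, THF, rt; then 22, PdCl2(dppf) (5 mol%), AsPh3, Cs2CO3, DMF/THF/H2O, rt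
Reagents that add atoms: none
Why: 9-BBN hydroborates the monosubstituted C11=C12 alkene at C12 much faster than the ring C6=C7 alkene, and B-alkyl Suzuki–Miyaura coupling with the enol triflate forms C12–C13 with retention of the E geometry.

Step 14
Reactants: 24
Product: 25 ethyl (13E)-8β-hydroxy-17-norlabda-6,13-dien-15-oate
Conditions: HF·pyridine, pyridine, THF, 0 °C to rt
Reagents that add atoms: none
Why: Fluoride-driven cleavage of the secondary allylic silyl ether under buffered conditions leaves the ester and both alkenes untouched.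

Step 15
Reactants: 25
Product: 26 ethyl (13E)-8-oxo-17-norlabda-6,13-dien-15-oate
Conditions: Dess–Martin periodinane, NaHCO3, CH2Cl2, rt
Reagents that add atoms: none
Why: Dess–Martin oxidation of the allylic alcohol gives the C6=C7–C8=O enone; the equatorial C9 side chain is also the thermodynamic arrangement next to the ketone.

Step 16
Reactants: 26
Product: 28 ethyl (13E)-8-(trifluoromethylsulfonyloxy)-17-norlabda-7,13-dien-15-oate, via lithium enolate 27 (not isolated)
Conditions: LiBH(s-Bu)3, THF, −78 °C; then PhNTf2, −78 °C to rt; aq. NH4Cl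
Reagents that add atoms: N-phenylbis(trifluoromethanesulfonimide), O=S(=O)(N(c1ccccc1)S(=O)(=O)C(F)(F)F)C(F)(F)F
Why: Conjugate reduction–enolate trapping: 1,4-hydride delivery to C6 of the β-unsubstituted cyclohexenone generates only the C7=C8 enolate, and O-sulfonylation fixes the double bond at C7–C8 without touching C9 or the less electrophilic side-chain enoate.

Step 17
Reactants: 28
Product: 29 ethyl (13E)-labda-7,13-dien-15-oate
Conditions: MeMgBr, Fe(acac)3 (10 mol%), THF/NMP, −30 °C
Reagents that add atoms: methylmagnesium bromide, C[Mg]Br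
Why: Iron-catalysed Kumada-type cross-coupling of the alkenyl triflate with MeMgBr is fast at −30 °C, faster than Grignard addition to the hindered enoate, and installs C17 on C8 with the C7=C8 alkene in place.

Step 18
Reactants: 29
Product: 30 (13E)-labda-7,13-dien-15-ol
Conditions: i-Bu2AlH, CH2Cl2, −78 to 0 °C; aq. potassium sodium tartrate
Reagents that add atoms: none
Why: 1,2-Reduction of the α,β-unsaturated ester by i-Bu2AlH gives the E allylic alcohol and does not affect the isolated trisubstituted alkenes.

Step 19
Reactants: 30; 31 Meldrum's acid (2,2-dimethyl-1,3-dioxane-4,6-dione)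
Product: 32 (13E)-labda-7,13-dien-15-yl hydrogen malonate (target)
Conditions: toluene, 100 °C
Reagents that add atoms: none
Why: Thermal alcoholysis of Meldrum's acid opens the dioxanedione with loss of acetone and gives the malonic half ester directly, below the temperature at which it decarboxylates.

## Compound list

1 | (5-chloropent-1-yn-1-yl)trimethylsilane | C[Si](C)(C)C#CCCCCl | starting material
2 | 3-methylbut-2-enal | CC(C)=CC=O | starting material
3 | [5-(trimethylsilyl)pent-4-yn-1-yl]magnesium chloride | C[Si](C)(C)C#CCCC[Mg]Cl | intermediate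
4 | trimethylsilyl enol ether of 5 (E/Z mixture) | C[Si](C)(C)C#CCCCC(C)(C)C=CO[Si](C)(C)C | intermediate
5 | 3,3-dimethyl-8-(trimethylsilyl)oct-7-ynal | C[Si](C)(C)C#CCCCC(C)(C)CC=O | intermediate
6 | (6,6-dimethylnon-8-en-1-yn-1-yl)trimethylsilane | C=CCC(C)(C)CCCC#C[Si](C)(C)C | intermediate
7 | 4,4-dimethylnon-1-en-8-yne | C=CCC(C)(C)CCCC#C | intermediate
8 | [(1E)-2,6,6-trimethylnona-1,8-dien-1-yl]dimethylaluminium | C[Al](C)/C=C(\C)CCCC(C)(C)CC=C | intermediate
9 | ethyl (2E)-3,7,7-trimethyldeca-2,9-dienoate | CCOC(=O)/C=C(\C)CCCC(C)(C)CC=C | intermediate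
10 | (2E)-3,7,7-trimethyldeca-2,9-dienoic acid | OC(=O)/C=C(\C)CCCC(C)(C)CC=C | intermediate
11 | oxazolidin-2-one | O=C1NCCO1 | starting material
12 | (2E)-3,7,7-trimethyldeca-2,9-dienoic pivalic anhydride | CC(C)(C)C(=O)OC(=O)/C=C(\C)CCCC(C)(C)CC=C | intermediate
13 | 3-[(2E)-3,7,7-trimethyldeca-2,9-dienoyl]oxazolidin-2-one | O=C1OCCN1C(=O)/C=C(\C)CCCC(C)(C)CC=C | intermediate
14 | (E)-but-2-enal | C/C=C/C=O | starting material
15 | 3-[(2E,9E)-3,7,7-trimethyl-11-oxoundeca-2,9-dienoyl]oxazolidin-2-one | O=C1OCCN1C(=O)/C=C(\C)CCCC(C)(C)C/C=C/C=O | intermediate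
16 | 3-[(2E,8E,10E)-11-(tert-butyldimethylsilyloxy)-3,7,7-trimethylundeca-2,8,10-trienoyl]oxazolidin-2-one | O=C1OCCN1C(=O)/C=C(\C)CCCC(C)(C)/C=C/C=C/O[Si](C)(C)C(C)(C)C | intermediate
17 | Diels–Alder adduct: trans-fused labdane C1–C11 core, C6=C7, 5α-H, 10β-CH3, 8β-OTBS, 9β-C(=O)-oxazolidin-2-on-3-yl | CC(C)(C)[Si](C)(C)O[C@H]1C=C[C@H]2C(C)(C)CCC[C@]2(C)[C@H]1C(=O)N3CCOC3=O | intermediate
18 | C11 alcohol of the same core (8β-OTBS, C6=C7, 9β-CH2OH) | CC(C)(C)[Si](C)(C)O[C@H]1C=C[C@H]2C(C)(C)CCC[C@]2(C)[C@H]1CO | intermediate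
19 | C11 aldehyde of the same core (8β-OTBS, C6=C7, 9β-CHO) | CC(C)(C)[Si](C)(C)O[C@H]1C=C[C@H]2C(C)(C)CCC[C@]2(C)[C@H]1C=O | intermediate
20 | 9β-vinyl compound (C11=C12; 8β-OTBS, C6=C7) | CC(C)(C)[Si](C)(C)O[C@H]1C=C[C@H]2C(C)(C)CCC[C@]2(C)[C@H]1C=C | intermediate
21 | ethyl acetoacetate | CCOC(=O)CC(C)=O | starting material
22 | ethyl (2E)-3-(trifluoromethylsulfonyloxy)but-2-enoate | CCOC(=O)/C=C(\C)OS(=O)(=O)C(F)(F)F | intermediate
23 | B-(C12-alkyl)-9-borabicyclo[3.3.1]nonane from 20 | CC(C)(C)[Si](C)(C)O[C@H]1C=C[C@H]2C(C)(C)CCC[C@]2(C)[C@H]1CCB3C4CCCC3CCC4 | intermediate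
24 | ethyl (13E)-8β-(tert-butyldimethylsilyloxy)-17-norlabda-6,13-dien-15-oate | CC(C)(C)[Si](C)(C)O[C@H]1C=C[C@H]2C(C)(C)CCC[C@]2(C)[C@H]1CC/C(C)=C/C(=O)OCC | intermediate
25 | ethyl (13E)-8β-hydroxy-17-norlabda-6,13-dien-15-oate | O[C@H]1C=C[C@H]2C(C)(C)CCC[C@]2(C)[C@H]1CC/C(C)=C/C(=O)OCC | intermediate
26 | ethyl (13E)-8-oxo-17-norlabda-6,13-dien-15-oate | O=C1C=C[C@H]2C(C)(C)CCC[C@]2(C)[C@H]1CC/C(C)=C/C(=O)OCC | intermediate
27 | lithium C7=C8 enolate of ethyl (13E)-8-oxo-17-norlabd-13-en-15-oate | [Li]OC1=CC[C@H]2C(C)(C)CCC[C@]2(C)[C@H]1CC/C(C)=C/C(=O)OCC | intermediate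
28 | ethyl (13E)-8-(trifluoromethylsulfonyloxy)-17-norlabda-7,13-dien-15-oate | O=S(=O)(OC1=CC[C@H]2C(C)(C)CCC[C@]2(C)[C@H]1CC/C(C)=C/C(=O)OCC)C(F)(F)F | intermediate
29 | ethyl (13E)-labda-7,13-dien-15-oate | CC1=CC[C@H]2C(C)(C)CCC[C@]2(C)[C@H]1CC/C(C)=C/C(=O)OCC | intermediate
30 | (13E)-labda-7,13-dien-15-ol | CC1=CC[C@H]2C(C)(C)CCC[C@]2(C)[C@H]1CC/C(C)=C/CO | intermediate
31 | Meldrum's acid | CC1(C)OC(=O)CC(=O)O1 | starting material
32 | (5S,9S,10S,13E)-labda-7,13-dien-15-yl hydrogen malonate (CNP0279336.1) | CC1=CC[C@H]2C(C)(C)CCC[C@]2(C)[C@H]1CC/C(C)=C/COC(=O)CC(=O)O | target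

## Step count

Total: 19 steps. Longest linear sequence: 18 steps (steps 1–11 and 13–19, from 1 to 32); step 12 is a one-step branch.

## Steps most likely to fail

Step 8 (the cycloaddition). In the chelate the β-methyl group of the dienophile points toward a tert-butyl group of the ligand, so the catalyst–substrate complex may react too slowly. The silyl dienol ether may meanwhile be desilylated or oligomerised by the Lewis acid, and a distorted chelate may erode endo or facial selectivity. Fallback: auxiliary control in place of catalyst control. Acid 10 would be acylated (t-BuCOCl, Et3N, LiCl) with (4S)-4-benzyloxazolidin-2-one to give the chiral imide F1. The same cross-metathesis with 14 would give the enal F2, and TBSOTf/Et3N would give the silyl dienol ether F3. Me2AlCl (CH2Cl2, −78 to −30 °C) would then promote the cycloaddition through the chelated s-cis imide, the benzyl group blocking the Re face of C9, to give the adduct F4. LiBH4 would cleave the auxiliary and return the route to alcohol 18.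

Step 9 (reductive cleavage of the imide). The exocyclic carbonyl sits on C9 between the quaternary C10 and the silyloxy-bearing C8, so hydride may attack the ring carbonyl of the oxazolidinone instead and open the heterocycle. Fallback: from 17, LiSEt (EtSH, n-BuLi, THF, 0 °C), a small and soft nucleophile selective for the exocyclic carbonyl, would give the S-ethyl thioester F5. Fukuyama reduction (Et3SiH, Pd/C, acetone, rt) would then give aldehyde 19 directly.

Step 16 (conjugate reduction and triflation). 1,2-Reduction of the C8 ketone may compete with hydride delivery to C6, or the boron-bound enolate may be sulfonylated sluggishly. Fallback: from enone 26, conjugate reduction with [(Ph3P)CuH]6 (benzene, rt) would give the saturated C8 ketone F6. Kinetic deprotonation at the C7 methylene (not the hindered C9 methine) with KN(SiMe3)2 (THF, −78 °C) followed by PhNTf2 would give the same triflate 28.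

## Further compounds

F1 | step 8 | (4S)-4-benzyl-3-[(2E)-3,7,7-trimethyldeca-2,9-dienoyl]oxazolidin-2-one | O=C(/C=C(\C)CCCC(C)(C)CC=C)N1[C@@H](Cc2ccccc2)COC1=O
F2 | step 8 | (4S)-4-benzyl-3-[(2E,9E)-3,7,7-trimethyl-11-oxoundeca-2,9-dienoyl]oxazolidin-2-one | O=C(/C=C(\C)CCCC(C)(C)C/C=C/C=O)N1[C@@H](Cc2ccccc2)COC1=O
F3 | step 8 | (4S)-4-benzyl-3-[(2E,8E,10E)-11-(tert-butyldimethylsilyloxy)-3,7,7-trimethylundeca-2,8,10-trienoyl]oxazolidin-2-one | O=C(/C=C(\C)CCCC(C)(C)/C=C/C=C/O[Si](C)(C)C(C)(C)C)N1[C@@H](Cc2ccccc2)COC1=O
F4 | step 8 | Diels–Alder adduct as 17 but with the (4S)-4-benzyloxazolidin-2-one auxiliary on C11 | CC(C)(C)[Si](C)(C)O[C@H]1C=C[C@H]2C(C)(C)CCC[C@]2(C)[C@H]1C(=O)N3[C@@H](Cc4ccccc4)COC3=O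
F5 | step 9 | S-ethyl C11 thioester of the adduct core (8β-OTBS, C6=C7) | CC(C)(C)[Si](C)(C)O[C@H]1C=C[C@H]2C(C)(C)CCC[C@]2(C)[C@H]1C(=O)SCC
F6 | step 16 | ethyl (13E)-8-oxo-17-norlabd-13-en-15-oate | O=C1CC[C@H]2C(C)(C)CCC[C@]2(C)[C@H]1CC/C(C)=C/C(=O)OCC
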